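**Plan**
- Ring B is a phenol with OH at C4', the hydroxyalkyl chain ortho to it at C3' and the chromone para to it at C1'. This is the pattern of a 2-alkyl-4-substituted cyclohex-2-enone after loss of H2. Ring B is therefore re-saturated at C5'–C6' and then cut at C1'–C6' and C2'=C3'.
- These two cuts leave a (chromon-3-yl)acetaldehyde (C1', C2') and an alkyl vinyl ketone that brings C3'–C6' together with the protected side chain.
- Ring C is cut at O1–C2 and C2–C3 (C2 from DMF dimethyl acetal) and at C3–C4 (a salicylaldehyde plus a three-carbon acetal Grignard reagent, which also delivers C1' and C2').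
- Ring A comes from resorcinol. The prenyl group enters between two MOM ethers by directed lithiation. The third oxygen (future O1) enters para to it by sterically ruled C–H borylation–oxidation, so only the 6-prenyl chromone can form.
- Forward order: ring A substituents, ring C, ring B by annulation, dehydrogenation of ring B, then one acid step for all protecting groups.
- The target has no stereocentre. The centres that appear on the way (carbinol carbon, C1', C5') form racemic or as mixtures, and all are erased.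

Key step: step 13

Remark: the locants C1'–C6' are those of ring B of the isoflavone (C1' bonded to C3 of the chromone, C4' bearing OH) and are used for the same carbons in all precursors. The tertiary alcohol is carried as its triethylsilyl ether from step 11 to step 16.

Step 1
Reactants: 1 resorcinol (benzene-1,3-diol)
Product: 2 bis-MOM ether 1,3-bis(methoxymethoxy)benzene
Conditions: NaH (2.4 equiv), MOMCl (2.4 equiv), DMF, 0 °C → rt
Reagents that add atoms: chloromethyl methyl ether (MOMCl), COCCl
Why: Standard MOM protection (Williamson-type O-alkylation of the bis-phenoxide by the reactive α-chloro ether), which also installs the two groups that direct the lithiation of step 2.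

Step 2
Reactants: 2 bis-MOM ether 1,3-bis(methoxymethoxy)benzene; 3 prenyl bromide (1-bromo-3-methylbut-2-ene)
Product: 5 prenylarene 1,3-bis(methoxymethoxy)-2-(3-methylbut-2-en-1-yl)benzene, via aryllithium 4 (not isolated)
Conditions: n-BuLi (1.1 equiv), THF, 0 °C → rt; 3 (1.2 equiv), −78 °C → rt
Reagents that add atoms: n-butyllithium, [Li]CCCC (lithium of 4 only)
Why: Directed ortho-metalation: the two MOM ethers cooperate to place lithium on the carbon between them, and the aryllithium displaces bromide at the primary end of 3 (SN2), the routine entry to 2-prenylresorcinol ethers.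

Step 3
Reactants: 5 prenylarene 1,3-bis(methoxymethoxy)-2-(3-methylbut-2-en-1-yl)benzene
Product: 7 phenol 3,5-bis(methoxymethoxy)-4-(3-methylbut-2-en-1-yl)phenol, via pinacol boronate 6 (not isolated)
Conditions: [Ir(OMe)(cod)]2 (1.5 mol %), 4,4'-di-tert-butyl-2,2'-bipyridine (3 mol %), B2pin2 (0.6 equiv), THF, 65 °C; then aq. NaOH, 30% H2O2, 0 °C → rt
Reagents that add atoms: hydrogen peroxide, OO (phenol oxygen of 7); bis(pinacolato)diboron, CC1(C)OB(OC1(C)C)B1OC(C)(C)C(C)(C)O1 (boryl group of 6 only)
Why: One-pot iridium-catalysed aromatic C–H borylation and boronate oxidation: the borylation is ruled by sterics and in this 1,2,3-trisubstituted ring can only take the C–H that has hydrogen on both sides (para to the prenyl group), a trisubstituted alkene is a poor partner for the iridium boryl species, and alkaline peroxide leaves an unactivated alkene alone.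

Step 4
Reactants: 7 phenol 3,5-bis(methoxymethoxy)-4-(3-methylbut-2-en-1-yl)phenol
Product: 9 salicylaldehyde 6-hydroxy-2,4-bis(methoxymethoxy)-3-(3-methylbut-2-en-1-yl)benzaldehyde, via magnesium-bound salicyl alcohol 8 (not isolated)
Conditions: MgCl2 (2 equiv), Et3N (4 equiv), (CH2O)n (6 equiv), MeCN, 75 °C; cold aq. citric acid
Reagents that add atoms: formaldehyde (as paraformaldehyde), C=O
Why: Casnati–Skattebøl ortho-formylation: the magnesium phenoxide delivers formaldehyde only to an ortho carbon, a second formaldehyde takes up hydride from alkoxide 8, and since the two ortho positions are equivalent by symmetry and the para position is blocked a single aldehyde should result, with the free hydroxyl on the oxygen that becomes O1.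

Step 5
Reactants: 9 salicylaldehyde 6-hydroxy-2,4-bis(methoxymethoxy)-3-(3-methylbut-2-en-1-yl)benzaldehyde; 10 3-bromo-1,1-dimethoxypropane
Product: 12 racemic carbinol 1-[6-hydroxy-2,4-bis(methoxymethoxy)-3-(3-methylbut-2-en-1-yl)phenyl]-4,4-dimethoxybutan-1-ol, via Grignard reagent 11 (not isolated)
Conditions: 10, Mg, THF, 20–25 °C; 9 added to 11 (2.3 equiv), THF, 0 °C; pH 7 phosphate buffer
Reagents that add atoms: magnesium, [Mg] (metal of 11 only)
Why: Grignard addition to an aldehyde, in which the first equivalent of 11 is spent on the phenol, the β-metallated acetal is made and used at or below room temperature to avoid its fragmentation, the buffered work-up keeps the γ-hydroxy acetal from closing to a cyclic acetal, and the racemic carbinol centre disappears in step 6.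

Step 6
Reactants: 12 racemic carbinol 1-[6-hydroxy-2,4-bis(methoxymethoxy)-3-(3-methylbut-2-en-1-yl)phenyl]-4,4-dimethoxybutan-1-ol
Product: 13 ketone 1-[6-hydroxy-2,4-bis(methoxymethoxy)-3-(3-methylbut-2-en-1-yl)phenyl]-4,4-dimethoxybutan-1-one
Conditions: MnO2 (15 equiv), CH2Cl2, rt
Reagents that add atoms: none
Why: MnO2 oxidation of an activated benzylic alcohol under neutral heterogeneous conditions, which spares acetal, MOM ethers and alkene and gives a ketone whose phenol is tied up in a hydrogen bond.

Step 7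
Reactants: 13 ketone 1-[6-hydroxy-2,4-bis(methoxymethoxy)-3-(3-methylbut-2-en-1-yl)phenyl]-4,4-dimethoxybutan-1-one
Product: 15 chromone acetal 3-(2,2-dimethoxyethyl)-5,7-bis(methoxymethoxy)-6-(3-methylbut-2-en-1-yl)-4H-chromen-4-one, via enaminone 14 (not isolated)
Conditions: Me2NCH(OMe)2 (4 equiv), toluene, 100 °C; then SiO2, CH2Cl2, rt
Reagents that add atoms: N,N-dimethylformamide dimethyl acetal, COC(OC)N(C)C
Why: Standard one-carbon chromone closure: DMF dimethyl acetal condenses at the ketone α-methylene to enaminone 14, the ortho phenol adds to its β-carbon and dimethylamine leaves (6-endo-trig addition–elimination), and as only the oxygen para to the prenyl group is free the 6-prenyl isomer alone can form.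

Step 8
Reactants: 15 chromone acetal 3-(2,2-dimethoxyethyl)-5,7-bis(methoxymethoxy)-6-(3-methylbut-2-en-1-yl)-4H-chromen-4-one
Product: 16 aldehyde 2-[5,7-bis(methoxymethoxy)-6-(3-methylbut-2-en-1-yl)-4-oxo-4H-chromen-3-yl]acetaldehyde
Conditions: 10% aq. oxalic acid on SiO2, CH2Cl2, rt; filtration
Reagents that add atoms: water, O
Why: Acid-catalysed acetal hydrolysis, selective because the acetal of an aliphatic aldehyde ionises far more readily than the formaldehyde-derived aryl MOM acetals, run on wet silica so that the sensitive aldehyde is obtained by filtration and used at once.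

Step 9
Reactants: 17 ethyl 5-oxohexanoate
Product: 19 lactone 6,6-dimethyloxan-2-one, via bromomagnesium alkoxide 18 (not isolated)
Conditions: MeMgBr (1.05 equiv), THF, −78 °C → rt; aq. NH4Cl
Reagents that add atoms: methylmagnesium bromide, C[Mg]Br
Why: Chemoselective Grignard addition to the ketone in preference to the ester at low temperature, followed on warming by lactonisation of tertiary alkoxide 18 onto the ester.

Step 10
Reactants: 19 lactone 6,6-dimethyloxan-2-one
Product: 20 hydroxy amide 5-hydroxy-N-methoxy-N,5-dimethylhexanamide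
Conditions: MeNH(OMe)·HCl (2 equiv), AlMe3 (2 equiv), CH2Cl2, 0 °C → rt; aq. Rochelle salt
Reagents that add atoms: N,O-dimethylhydroxylamine hydrochloride, CNOC.Cl
Why: Weinreb aminolysis of a lactone by the aluminium amide formed from AlMe3 and the amine hydrochloride, a routine ring opening that gives the hydroxy amide.

Step 11
Reactants: 20 hydroxy amide 5-hydroxy-N-methoxy-N,5-dimethylhexanamide
Product: 21 silyl ether N-methoxy-N,5-dimethyl-5-(triethylsilyloxy)hexanamide
Conditions: TESOTf (1.3 equiv), 2,6-lutidine (2 equiv), CH2Cl2, 0 °C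
Reagents that add atoms: triethylsilyl trifluoromethanesulfonate, CC[Si](CC)(CC)OS(=O)(=O)C(F)(F)F
Why: Silyl triflate–lutidine silylation, the usual method for a hindered tertiary alcohol, which stops relactonisation, saves base in steps 12 and 14 and gives an ether that falls off in the final acid step.

Step 12
Reactants: 21 silyl ether N-methoxy-N,5-dimethyl-5-(triethylsilyloxy)hexanamide
Product: 23 vinyl ketone 7-methyl-7-(triethylsilyloxy)oct-1-en-3-one, via tetrahedral magnesium adduct 22 (not isolated)
Conditions: CH2=CHMgBr (1.4 equiv), THF, −10 °C; inverse quench into cold 1 M aq. NaHSO4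
Reagents that add atoms: vinylmagnesium bromide, C=C[Mg]Br
Why: Weinreb ketone synthesis: chelate 22 survives until the quench so that no second addition occurs, and the inverse acidic quench protonates the released N,O-dimethylhydroxylamine before it can add to the vinyl ketone.

Step 13
Reactants: 16 aldehyde 2-[5,7-bis(methoxymethoxy)-6-(3-methylbut-2-en-1-yl)-4-oxo-4H-chromen-3-yl]acetaldehyde; 23 vinyl ketone 7-methyl-7-(triethylsilyloxy)oct-1-en-3-one
Product: 26 racemic cyclohexenone 5,7-bis(methoxymethoxy)-6-(3-methylbut-2-en-1-yl)-3-{3-[3-methyl-3-(triethylsilyloxy)butyl]-4-oxocyclohex-2-en-1-yl}-4H-chromen-4-one, via pyrrolidine enamine 24 (not isolated), via keto aldehyde 25 (not isolated)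
Conditions: pyrrolidine (1.05 equiv), 4 Å MS, toluene, 0 °C → rt; 23 (1.1 equiv), rt → 40 °C; AcOH–NaOAc–H2O, 60 °C
Reagents that add atoms: pyrrolidine, C1CCNC1 (amine part of 24 only); water, O (aldehyde oxygen of 25 only)
Why: Pyrrolidine condenses with the aldehyde of 16 much faster than it can add to the electron-rich chromone, and the resulting E-enamine 24 attacks the unsubstituted terminus of vinyl ketone 23 through its β-carbon (the future C1'), which forms the C1'–C6' bond before buffered hydrolysis frees keto aldehyde 25. In the pyrrolidinium acetate medium the ketone of 25 enolises (or forms its enamine) toward the methylene that carries the side chain (C3'), this carbon adds to the aldehyde carbon C2', and loss of water gives the conjugated C2'=C3' enone. The sequence is the Stork enamine version of the Robinson annulation, the established route from arylacetaldehydes and alkyl vinyl ketones to 4-arylcyclohex-2-enones. Ring B closes in a favoured 6-(enolendo)-exo-trig aldol step. The single new stereocentre C1' is formed without control, so 26 is racemic, which is of no consequence because C1' becomes sp2 in step 15. Three selectivities are needed and all rest on the substrates: the aldol regiochemistry is fixed because enolisation toward C5' or at C1' could only close four-membered rings, a second Michael addition is held back by the equimolar preformed enamine and by crowding at the now tertiary C1', and any reversible amine addition at C2 of the chromone is undone when the acetic acid buffer re-closes the pyranone.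

Step 14
Reactants: 26 racemic cyclohexenone 5,7-bis(methoxymethoxy)-6-(3-methylbut-2-en-1-yl)-3-{3-[3-methyl-3-(triethylsilyloxy)butyl]-4-oxocyclohex-2-en-1-yl}-4H-chromen-4-one
Product: 28 selenide 5,7-bis(methoxymethoxy)-6-(3-methylbut-2-en-1-yl)-3-{3-[3-methyl-3-(triethylsilyloxy)butyl]-4-oxo-5-(phenylselanyl)cyclohex-2-en-1-yl}-4H-chromen-4-one (diastereomer mixture), via lithium enolate 27 (not isolated)
Conditions: LDA (1.15 equiv), THF, −78 °C; PhSeCl (1.2 equiv), THF, −78 °C; aq. NH4Cl
Reagents that add atoms: benzeneselenenyl chloride, Cl[Se]c1ccccc1; lithium diisopropylamide, CC(C)N([Li])C(C)C (lithium of 27 only)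
Why: α-Selenenylation of a ketone enolate: LDA deprotonates a cyclohexenone kinetically at the α' methylene (C5') to the cross-conjugated enolate 27, which captures PhSeCl at −78 °C much faster than the prenyl alkene can, and the uncontrolled configuration at C5' is irrelevant.

Step 15
Reactants: 28 selenide 5,7-bis(methoxymethoxy)-6-(3-methylbut-2-en-1-yl)-3-{3-[3-methyl-3-(triethylsilyloxy)butyl]-4-oxo-5-(phenylselanyl)cyclohex-2-en-1-yl}-4H-chromen-4-one
Product: 31 protected isoflavone 3-{4-hydroxy-3-[3-methyl-3-(triethylsilyloxy)butyl]phenyl}-5,7-bis(methoxymethoxy)-6-(3-methylbut-2-en-1-yl)-4H-chromen-4-one, via selenoxide 29 (not isolated), via cross-conjugated dienone 30 (not isolated)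
Conditions: 30% aq. H2O2 (3 equiv), pyridine (3 equiv), CH2Cl2, 0 °C → rt
Reagents that add atoms: hydrogen peroxide, OO (selenoxide oxygen of 29 only)
Why: Selenoxide syn-elimination: oxidation at selenium is far faster than alkene epoxidation, selenoxide 29 eliminates toward C6' below room temperature, and the resulting 4-H-cyclohexa-2,5-dienone 30 tautomerises irreversibly to the phenol, which removes the C1' stereocentre.

Step 16
Reactants: 31 protected isoflavone 3-{4-hydroxy-3-[3-methyl-3-(triethylsilyloxy)butyl]phenyl}-5,7-bis(methoxymethoxy)-6-(3-methylbut-2-en-1-yl)-4H-chromen-4-one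
Product: 32 coloratanin A 5,7-dihydroxy-3-[4-hydroxy-3-(3-hydroxy-3-methylbutyl)phenyl]-6-(3-methylbut-2-en-1-yl)-4H-chromen-4-one
Conditions: HCl (about 1 M, from conc. aq. HCl), MeOH, rt → 35 °C; NaHCO3
Reagents that add atoms: none
Why: Acid-catalysed methanolysis of the two aryl MOM acetals and of the tertiary TES ether in one operation, under the dilute, near-ambient conditions customary for prenylated flavonoid MOM ethers, which stay below the acidity and temperature at which the tertiary alcohol or the prenyl group would cyclise onto a neighbouring phenol.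

**Compound list**
1 | resorcinol (benzene-1,3-diol) | Oc1cccc(O)c1 | starting material
2 | 1,3-bis(methoxymethoxy)benzene | COCOc1cccc(OCOC)c1 | intermediate
3 | prenyl bromide (1-bromo-3-methylbut-2-ene) | CC(C)=CCBr | starting material
4 | [2,6-bis(methoxymethoxy)phenyl]lithium | [Li]c1c(OCOC)cccc1OCOC | intermediate
5 | 1,3-bis(methoxymethoxy)-2-(3-methylbut-2-en-1-yl)benzene | COCOc1cccc(OCOC)c1CC=C(C)C | intermediate
6 | 2-[3,5-bis(methoxymethoxy)-4-(3-methylbut-2-en-1-yl)phenyl]-4,4,5,5-tetramethyl-1,3,2-dioxaborolane | CC(C)=CCc1c(OCOC)cc(cc1OCOC)B1OC(C)(C)C(C)(C)O1 | intermediate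
7 | 3,5-bis(methoxymethoxy)-4-(3-methylbut-2-en-1-yl)phenol | CC(C)=CCc1c(OCOC)cc(O)cc1OCOC | intermediate
8 | 2-(hydroxymethyl)-3,5-bis(methoxymethoxy)-4-(3-methylbut-2-en-1-yl)phenol, present as its magnesium salt and drawn in the neutral form | CC(C)=CCc1c(OCOC)cc(O)c(CO)c1OCOC | intermediate
9 | 6-hydroxy-2,4-bis(methoxymethoxy)-3-(3-methylbut-2-en-1-yl)benzaldehyde | CC(C)=CCc1c(OCOC)cc(O)c(C=O)c1OCOC | intermediate
10 | 3-bromo-1,1-dimethoxypropane | COC(CCBr)OC | starting material
11 | (3,3-dimethoxypropyl)magnesium bromide | COC(CC[Mg]Br)OC | intermediate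
12 | 1-[6-hydroxy-2,4-bis(methoxymethoxy)-3-(3-methylbut-2-en-1-yl)phenyl]-4,4-dimethoxybutan-1-ol, racemic | COC(CCC(O)c1c(O)cc(OCOC)c(CC=C(C)C)c1OCOC)OC | intermediate
13 | 1-[6-hydroxy-2,4-bis(methoxymethoxy)-3-(3-methylbut-2-en-1-yl)phenyl]-4,4-dimethoxybutan-1-one | COC(CCC(=O)c1c(O)cc(OCOC)c(CC=C(C)C)c1OCOC)OC | intermediate
14 | 2-[(dimethylamino)methylidene]-1-[6-hydroxy-2,4-bis(methoxymethoxy)-3-(3-methylbut-2-en-1-yl)phenyl]-4,4-dimethoxybutan-1-one | COC(CC(=CN(C)C)C(=O)c1c(O)cc(OCOC)c(CC=C(C)C)c1OCOC)OC | intermediate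
15 | 3-(2,2-dimethoxyethyl)-5,7-bis(methoxymethoxy)-6-(3-methylbut-2-en-1-yl)-4H-chromen-4-one | COC(Cc1coc2cc(OCOC)c(CC=C(C)C)c(OCOC)c2c1=O)OC | intermediate
16 | 2-[5,7-bis(methoxymethoxy)-6-(3-methylbut-2-en-1-yl)-4-oxo-4H-chromen-3-yl]acetaldehyde | O=CCc1coc2cc(OCOC)c(CC=C(C)C)c(OCOC)c2c1=O | intermediate
17 | ethyl 5-oxohexanoate | CCOC(=O)CCCC(C)=O | starting material
18 | bromomagnesium alkoxide of ethyl 5-hydroxy-5-methylhexanoate | CCOC(=O)CCCC(C)(C)O[Mg]Br | intermediate
19 | 6,6-dimethyloxan-2-one | CC1(C)CCCC(=O)O1 | intermediate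
20 | 5-hydroxy-N-methoxy-N,5-dimethylhexanamide | CON(C)C(=O)CCCC(C)(C)O | intermediate
21 | N-methoxy-N,5-dimethyl-5-(triethylsilyloxy)hexanamide | CON(C)C(=O)CCCC(C)(C)O[Si](CC)(CC)CC | intermediate
22 | bromomagnesium alkoxide of 3-[methoxy(methyl)amino]-7-methyl-7-(triethylsilyloxy)oct-1-en-3-ol, racemic | C=CC(O[Mg]Br)(CCCC(C)(C)O[Si](CC)(CC)CC)N(C)OC | intermediate
23 | 7-methyl-7-(triethylsilyloxy)oct-1-en-3-one | C=CC(=O)CCCC(C)(C)O[Si](CC)(CC)CC | intermediate
24 | 5,7-bis(methoxymethoxy)-6-(3-methylbut-2-en-1-yl)-3-[(E)-2-(pyrrolidin-1-yl)ethenyl]-4H-chromen-4-one | O=c1c(/C=C/N2CCCC2)coc2cc(OCOC)c(CC=C(C)C)c(OCOC)c12 | intermediate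
25 | 2-[5,7-bis(methoxymethoxy)-6-(3-methylbut-2-en-1-yl)-4-oxo-4H-chromen-3-yl]-9-methyl-5-oxo-9-(triethylsilyloxy)decanal, racemic | O=CC(CCC(=O)CCCC(C)(C)O[Si](CC)(CC)CC)c1coc2cc(OCOC)c(CC=C(C)C)c(OCOC)c2c1=O | intermediate
26 | 5,7-bis(methoxymethoxy)-6-(3-methylbut-2-en-1-yl)-3-{3-[3-methyl-3-(triethylsilyloxy)butyl]-4-oxocyclohex-2-en-1-yl}-4H-chromen-4-one, racemic | O=C1CCC(c2coc3cc(OCOC)c(CC=C(C)C)c(OCOC)c3c2=O)C=C1CCC(C)(C)O[Si](CC)(CC)CC | intermediate
27 | cross-conjugated lithium enolate of 26 (C4'–O–Li, C4'=C5'), racemic | [Li]OC1=CCC(c2coc3cc(OCOC)c(CC=C(C)C)c(OCOC)c3c2=O)C=C1CCC(C)(C)O[Si](CC)(CC)CC | intermediate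
28 | 5,7-bis(methoxymethoxy)-6-(3-methylbut-2-en-1-yl)-3-{3-[3-methyl-3-(triethylsilyloxy)butyl]-4-oxo-5-(phenylselanyl)cyclohex-2-en-1-yl}-4H-chromen-4-one, diastereomer mixture | O=C1C([Se]c2ccccc2)CC(c2coc3cc(OCOC)c(CC=C(C)C)c(OCOC)c3c2=O)C=C1CCC(C)(C)O[Si](CC)(CC)CC | intermediate
29 | selenoxide of 28 (phenylseleninyl group at C5'), stereoisomer mixture | O=C1C([Se](=O)c2ccccc2)CC(c2coc3cc(OCOC)c(CC=C(C)C)c(OCOC)c3c2=O)C=C1CCC(C)(C)O[Si](CC)(CC)CC | intermediate
30 | 5,7-bis(methoxymethoxy)-6-(3-methylbut-2-en-1-yl)-3-{3-[3-methyl-3-(triethylsilyloxy)butyl]-4-oxocyclohexa-2,5-dien-1-yl}-4H-chromen-4-one, racemic | O=C1C=CC(c2coc3cc(OCOC)c(CC=C(C)C)c(OCOC)c3c2=O)C=C1CCC(C)(C)O[Si](CC)(CC)CC | intermediate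
31 | 3-{4-hydroxy-3-[3-methyl-3-(triethylsilyloxy)butyl]phenyl}-5,7-bis(methoxymethoxy)-6-(3-methylbut-2-en-1-yl)-4H-chromen-4-one | Oc1ccc(-c2coc3cc(OCOC)c(CC=C(C)C)c(OCOC)c3c2=O)cc1CCC(C)(C)O[Si](CC)(CC)CC | intermediate
32 | coloratanin A, 5,7-dihydroxy-3-[4-hydroxy-3-(3-hydroxy-3-methylbutyl)phenyl]-6-(3-methylbut-2-en-1-yl)-4H-chromen-4-one | CC(C)=CCc1c(O)cc2occ(-c3ccc(O)c(CCC(C)(C)O)c3)c(=O)c2c1O | target

**Step count**
- Total step count: 16.
- Longest linear sequence: 12 steps (steps 1–8, then 13–16).
- The vinyl ketone branch (steps 9–12) has four steps.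

**The three steps most likely to fail**

**Step 13 (annulation).**
- What may go wrong: amine attack at C2 of the chromone with opening of the pyranone, a second Michael addition at C1', polymerisation of the vinyl ketone, and self-condensation of the aldehyde before the enamine is complete.
- The fallback sets out from 16 (with 23) and comes back at 26. It keeps both ring-forming bonds, replaces the amine-based donor by a silyl enol ether and separates the two events.
- TBSOTf/Et3N (CH2Cl2, 0 °C) converts 16 into the silyl enol ether 3-[2-(tert-butyldimethylsilyloxy)ethenyl]-5,7-bis(methoxymethoxy)-6-(3-methylbut-2-en-1-yl)-4H-chromen-4-one F1.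
- A Mukaiyama–Michael addition of the silyl enol ether to 23 (BF3·OEt2, CH2Cl2, −78 °C, aq. NaHCO3 work-up) forms the C1'–C6' bond with no amine present. It stops after one addition because the product aldehyde is no longer a nucleophile.
- Keto aldehyde 25 is then isolated and closed in a separate aldol condensation with catalytic dibenzylammonium trifluoroacetate in warm toluene to give 26.

**Step 8 (release of the aldehyde).**
- What may go wrong: loss of the peri MOM ether at C5 under acid, attack of the C4 carbonyl oxygen on the freed aldehyde (furan-type closure), and aldol self-condensation on the support. Thermal decay of the acetal Grignard reagent in step 5 belongs to the same weak point.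
- The fallback sets out from 9 and comes back at 16. It reaches the aldehyde by oxidation under neutral conditions instead of by hydrolysis.
- (3-Bromopropoxy)-tert-butyldimethylsilane and Mg give [3-(tert-butyldimethylsilyloxy)propyl]magnesium bromide F2.
- Used at 2.3 equiv, this reagent adds to 9 to give the carbinol 4-(tert-butyldimethylsilyloxy)-1-[6-hydroxy-2,4-bis(methoxymethoxy)-3-(3-methylbut-2-en-1-yl)phenyl]butan-1-ol F3.
- MnO2 then gives the ketone 4-(tert-butyldimethylsilyloxy)-1-[6-hydroxy-2,4-bis(methoxymethoxy)-3-(3-methylbut-2-en-1-yl)phenyl]butan-1-one F4.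
- DMF dimethyl acetal at 100 °C leads through the enaminone 4-(tert-butyldimethylsilyloxy)-2-[(dimethylamino)methylidene]-1-[6-hydroxy-2,4-bis(methoxymethoxy)-3-(3-methylbut-2-en-1-yl)phenyl]butan-1-one F5 to the chromone 3-[2-(tert-butyldimethylsilyloxy)ethyl]-5,7-bis(methoxymethoxy)-6-(3-methylbut-2-en-1-yl)-4H-chromen-4-one F6.
- TBAF buffered with AcOH frees the alcohol 3-(2-hydroxyethyl)-5,7-bis(methoxymethoxy)-6-(3-methylbut-2-en-1-yl)-4H-chromen-4-one F7.
- Dess–Martin periodinane with NaHCO3 (CH2Cl2, 0 °C) oxidises this alcohol to 16.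

**Step 3 (C–H borylation beside the alkene).**
- What may go wrong: hydroboration or migration of the prenyl double bond by iridium hydride and boryl species, and sluggish borylation of the electron-rich ring.
- The fallback sets out from 2 and comes back at 7. It introduces the third oxygen before any alkene is present.
- Under the same iridium catalysis 2 is borylated at its only unhindered C–H to 2-[3,5-bis(methoxymethoxy)phenyl]-4,4,5,5-tetramethyl-1,3,2-dioxaborolane F8.
- Oxidation with NaOH/H2O2 gives 3,5-bis(methoxymethoxy)phenol F9.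
- TIPSCl/imidazole gives [3,5-bis(methoxymethoxy)phenoxy]triisopropylsilane F10.
- n-BuLi lithiates between the two MOM ethers, since the bulky silyl ether shields the other two positions, to give [2,6-bis(methoxymethoxy)-4-(triisopropylsilyloxy)phenyl]lithium F11.
- Alkylation with 3 gives [3,5-bis(methoxymethoxy)-4-(3-methylbut-2-en-1-yl)phenoxy]triisopropylsilane F12.
- TBAF then releases 7.

**Further compounds**
F1 | step 13 | 3-[2-(tert-butyldimethylsilyloxy)ethenyl]-5,7-bis(methoxymethoxy)-6-(3-methylbut-2-en-1-yl)-4H-chromen-4-one (E/Z mixture) | CC(C)(C)[Si](C)(C)OC=Cc1coc2cc(OCOC)c(CC=C(C)C)c(OCOC)c2c1=O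
F2 | step 8 | [3-(tert-butyldimethylsilyloxy)propyl]magnesium bromide | CC(C)(C)[Si](C)(C)OCCC[Mg]Br
F3 | step 8 | 4-(tert-butyldimethylsilyloxy)-1-[6-hydroxy-2,4-bis(methoxymethoxy)-3-(3-methylbut-2-en-1-yl)phenyl]butan-1-ol (racemic) | CC(C)(C)[Si](C)(C)OCCCC(O)c1c(O)cc(OCOC)c(CC=C(C)C)c1OCOC
F4 | step 8 | 4-(tert-butyldimethylsilyloxy)-1-[6-hydroxy-2,4-bis(methoxymethoxy)-3-(3-methylbut-2-en-1-yl)phenyl]butan-1-one | CC(C)(C)[Si](C)(C)OCCCC(=O)c1c(O)cc(OCOC)c(CC=C(C)C)c1OCOC
F5 | step 8 | 4-(tert-butyldimethylsilyloxy)-2-[(dimethylamino)methylidene]-1-[6-hydroxy-2,4-bis(methoxymethoxy)-3-(3-methylbut-2-en-1-yl)phenyl]butan-1-one | CN(C)C=C(CCO[Si](C)(C)C(C)(C)C)C(=O)c1c(O)cc(OCOC)c(CC=C(C)C)c1OCOC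
F6 | step 8 | 3-[2-(tert-butyldimethylsilyloxy)ethyl]-5,7-bis(methoxymethoxy)-6-(3-methylbut-2-en-1-yl)-4H-chromen-4-one | CC(C)(C)[Si](C)(C)OCCc1coc2cc(OCOC)c(CC=C(C)C)c(OCOC)c2c1=O
F7 | step 8 | 3-(2-hydroxyethyl)-5,7-bis(methoxymethoxy)-6-(3-methylbut-2-en-1-yl)-4H-chromen-4-one | OCCc1coc2cc(OCOC)c(CC=C(C)C)c(OCOC)c2c1=O
F8 | step 3 | 2-[3,5-bis(methoxymethoxy)phenyl]-4,4,5,5-tetramethyl-1,3,2-dioxaborolane | CC1(C)OB(OC1(C)C)c1cc(OCOC)cc(OCOC)c1
F9 | step 3 | 3,5-bis(methoxymethoxy)phenol | Oc1cc(OCOC)cc(OCOC)c1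
F10 | step 3 | [3,5-bis(methoxymethoxy)phenoxy]triisopropylsilane | CC(C)[Si](Oc1cc(OCOC)cc(OCOC)c1)(C(C)C)C(C)C
F11 | step 3 | [2,6-bis(methoxymethoxy)-4-(triisopropylsilyloxy)phenyl]lithium | [Li]c1c(OCOC)cc(O[Si](C(C)C)(C(C)C)C(C)C)cc1OCOC
F12 | step 3 | [3,5-bis(methoxymethoxy)-4-(3-methylbut-2-en-1-yl)phenoxy]triisopropylsilane | CC(C)=CCc1c(OCOC)cc(O[Si](C(C)C)(C(C)C)C(C)C)cc1OCOC
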